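**Plan**
- Retrosynthetic cuts: the C3–C4 ring bond (last), then C10–C1 (anti-aldol of a C8-acyloxy ethyl ketone with pent-4-enal), the C8–O ester bond, C4–I, C11–CH3, the lactone C–O bond with C6–H (alkynyl ketone reduction), C5–C6, and C7–C8 (syn-aldol of a succinate imide with 2-ethylacrolein).
- Forward order: the C6–C7–C8 chain; the cis-fused γ-lactone (ring B: O, C6, C7, C11, C12); C11 methylation; iodoalkene; epoxy ester; C9 ketone; aldol extension to C1–C3; finally the ten-membered carbocycle (ring A) is closed at C3–C4.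
- Enabling feature: C3 is an unfunctionalised primary CH2 two carbons from the C1 methoxy carbinol, so it can carry a carboxyl group that leaves as CO2. C4 is the methyl-bearing sp2 carbon of the E C4=C5 alkene next to the lactone carbon C6, so it can be an (E)-alkenyl iodide whose geometry is fixed before ring closure. The cis fusion of ring B at C6/C7 turns both chain ends to the same side.
- Stereochemistry: C7/C8 from the oxazolidinone syn-aldol; C6 from catalyst-controlled transfer hydrogenation; C11 from enolate methylation anti to the C7 substituent; C10/C1 from C8 in the (E)-boron-enolate anti-aldol; the epoxide from Sharpless epoxidation; C4=C5 geometry from syn-hydrozirconation.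

Key step: step 18

Assumption: the target is taken exactly as drawn (cis-fused C6/C7 lactone; epoxy ester of the tiglic series, carboxyl trans to the C3' methyl). Locants C1–C15 are the germacrane-type positions of the target (C1 methoxy carbon, C4=C5 alkene, C6 lactone carbinol, C7 ring fusion, C8 acyloxy carbon, C9 ketone, C10 and C11 methyl-bearing carbons, C12 lactone carbonyl). Compounds 1, 4, 5, 7, 12 and 23 are taken as commercial.

Step 1
Reactants: 1 (E)-2-methylbut-2-en-1-ol
Product: 2 [(2R,3R)-2,3-dimethyloxiran-2-yl]methanol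
Conditions: Ti(OiPr)4 (10 mol %), D-(−)-diisopropyl tartrate (12 mol %), tBuOOH, 4 Å molecular sieves, CH2Cl2, −20 °C
Reagents that add atoms: tert-butyl hydroperoxide, CC(C)(C)OO
Why: Sharpless asymmetric epoxidation of an allylic alcohol, in which the D-(−)-tartrate–titanium complex should deliver oxygen to the face that gives the (2R,3R)-epoxide while syn addition keeps CH2OH trans to the C3 methyl.

Step 2
Reactants: 2 epoxy alcohol
Product: 3 (2S,3R)-2,3-dimethyloxirane-2-carboxylic acid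
Conditions: TEMPO (20 mol %), PhI(OAc)2 (2.2 equiv), MeCN/H2O, 0 °C to rt
Reagents that add atoms: water, O
Why: oxoammonium-mediated oxidation of a primary alcohol to the acid through the aldehyde hydrate, which leaves both epoxide carbons untouched (the C2 descriptor changes only because CO2H outranks C3).

Step 3
Reactants: 4 (4R)-4-benzyl-1,3-oxazolidin-2-one; 5 4-tert-butoxy-4-oxobutanoic acid
Product: 6 tert-butyl 4-[(4R)-4-benzyl-2-oxo-1,3-oxazolidin-3-yl]-4-oxobutanoate
Conditions: DCC, DMAP (cat.), CH2Cl2, 0 °C to rt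
Reagents that add atoms: none
Why: Steglich-type carbodiimide N-acylation of the oxazolidinone, with no stereocentre involved.

Step 4
Reactants: 6 succinate imide; 7 2-methylidenebutanal (2-ethylacrolein)
Product: 9 tert-butyl (3R,4R)-3-{[(4R)-4-benzyl-2-oxo-1,3-oxazolidin-3-yl]carbonyl}-4-hydroxy-5-methylideneheptanoate, via dibutylboron Z-enolate 8 (not isolated)
Conditions: Bu2BOTf, iPr2NEt, CH2Cl2, 0 °C; then 7, −78 to 0 °C; pH 7 buffer work-up
Reagents that add atoms: dibutylboron triflate, CCCCB(CCCC)OS(=O)(=O)C(F)(F)F (its boron is carried only in 8)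
Why: Evans syn-aldol reaction, in which the imide (Z)-boron enolate reacts through a chair Zimmerman–Traxler transition state on the face away from the benzyl group and so sets C7 and C8 (3R,4R).

Step 5
Reactants: 9 aldol adduct
Product: 10 tert-butyl (3R,4R)-4-hydroxy-3-[methoxy(methyl)carbamoyl]-5-methylideneheptanoate
Conditions: Me3Al, MeONHMe·HCl, CH2Cl2, −20 to 0 °C
Reagents that add atoms: N,O-dimethylhydroxylamine hydrochloride, CNOC.Cl
Why: aluminium-amide aminolysis of the N-acyloxazolidinone (Weinreb amide formation) assisted by the free β-hydroxyl, which releases the auxiliary and should leave the hindered tert-butyl ester and both stereocentres intact.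

Step 6
Reactants: 10 Weinreb amide
Product: 11 tert-butyl (3R,4R)-4-[(tert-butyldimethylsilyl)oxy]-3-[methoxy(methyl)carbamoyl]-5-methylideneheptanoate
Conditions: TBSOTf, 2,6-lutidine, CH2Cl2, −78 to 0 °C
Reagents that add atoms: tert-butyldimethylsilyl triflate, CC(C)(C)[Si](C)(C)OS(=O)(=O)C(F)(F)F
Why: silyl ether formation, which blocks the C8 hydroxyl so that only the later C6 hydroxyl can lactonise onto C12.

Step 7
Reactants: 11 silyl ether; 12 prop-1-yn-1-ylmagnesium bromide
Product: 13 tert-butyl (3R,4R)-3-(but-2-ynoyl)-4-[(tert-butyldimethylsilyl)oxy]-5-methylideneheptanoate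
Conditions: THF, −20 to 0 °C; cold aq. NH4Cl
Reagents that add atoms: none
Why: Weinreb ketone synthesis, in which the chelated tetrahedral adduct prevents over-addition and the tert-butyl ester is too hindered to compete.

Step 8
Reactants: 13 alkynyl ketone
Product: 15 (4S,5R)-4-{(1R)-1-[(tert-butyldimethylsilyl)oxy]-2-methylidenebutyl}-5-(prop-1-yn-1-yl)oxolan-2-one, via hydroxy ester 14 (not isolated)
Conditions: Ru[(R,R)-TsNCH(Ph)CH(Ph)NH](p-cymene) (2 mol %), iPrOH, rt; evaporate; camphorsulfonic acid (10 mol %), CH2Cl2, rt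
Reagents that add atoms: none
Why: Noyori asymmetric transfer hydrogenation of an alkynyl ketone under neutral conditions should set C6 by catalyst control (the alkyne takes the role of the aryl group, so the (R,R)-catalyst gives the (R)-propargylic alcohol), and acid-catalysed intramolecular transesterification then closes ring B as the cis-4,5-disubstituted γ-lactone.

Step 9
Reactants: 15 lactone
Product: 17 (3S,4S,5R)-4-{(1R)-1-[(tert-butyldimethylsilyl)oxy]-2-methylidenebutyl}-3-methyl-5-(prop-1-yn-1-yl)oxolan-2-one, via lithium enolate 16 (not isolated)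
Conditions: LiN(SiMe3)2, THF, −78 °C; then MeI, −78 to −40 °C
Reagents that add atoms: iodomethane, CI; lithium bis(trimethylsilyl)amide, [Li+].C[Si](C)(C)[N-][Si](C)(C)C (its lithium is carried only in 16)
Why: lactone enolate alkylation, in which iodomethane should approach the face anti to the C7 side chain and the cis C6 propynyl group, setting C11 (S) trans to C7.

Step 10
Reactants: 17 methylated lactone
Product: 19 (3S,4S,5R)-4-{(1R)-1-[(tert-butyldimethylsilyl)oxy]-2-methylidenebutyl}-5-[(1E)-2-iodoprop-1-en-1-yl]-3-methyloxolan-2-one, via alkenylzirconocene chloride 18 (not isolated)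
Conditions: Cp2Zr(H)Cl (1.5 equiv), THF, rt; then I2, 0 °C
Reagents that add atoms: iodine, II; chlorohydridobis(cyclopentadienyl)zirconium, [H][Zr](Cl)(C1C=CC=C1)C1C=CC=C1 (its zirconium is carried only in 18)
Why: Schwartz hydrozirconation–iodination, in which syn addition places zirconium on the less hindered methyl-bearing C4 (distal to the branched C6) and iodinolysis with retention gives the (E)-2-iodoalkene.

Step 11
Reactants: 19 silyl ether
Product: 20 (3S,4R,5R)-4-[(1R)-1-hydroxy-2-methylidenebutyl]-5-[(1E)-2-iodoprop-1-en-1-yl]-3-methyloxolan-2-one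
Conditions: HF·pyridine, pyridine/THF, 0 °C to rt
Reagents that add atoms: none
Why: fluoride-mediated silyl ether cleavage under weakly acidic conditions, which avoids a free alkoxide at C8 and so should not cause translactonisation.

Step 12
Reactants: 20 C8 alcohol; 3 epoxy acid
Product: 21 (1R)-1-{(2R,3S,4S)-2-[(1E)-2-iodoprop-1-en-1-yl]-4-methyl-5-oxooxolan-3-yl}-2-methylidenebutyl (2S,3R)-2,3-dimethyloxirane-2-carboxylate
Conditions: 2-methyl-6-nitrobenzoic anhydride, Et3N, DMAP (cat.), CH2Cl2, rt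
Reagents that add atoms: none
Why: Shiina esterification through the mixed anhydride of 3, an acyl transfer at oxygen that retains C8 and both epoxide centres.

Step 13
Reactants: 21 epoxy ester
Product: 22 (1R)-1-{(2R,3S,4S)-2-[(1E)-2-iodoprop-1-en-1-yl]-4-methyl-5-oxooxolan-3-yl}-2-oxobutyl (2S,3R)-2,3-dimethyloxirane-2-carboxylate
Conditions: O3 (1.05 equiv, saturated CH2Cl2 solution), CH2Cl2, −78 °C; then Me2S
Reagents that add atoms: ozone, [O-][O+]=O
Why: ozonolysis, in which the 1,1-disubstituted alkene should react ahead of the iodine-deactivated trisubstituted alkene and unveil the C9 ethyl ketone.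

Step 14
Reactants: 22 ethyl ketone; 23 pent-4-enal
Product: 25 (1R,3S,4S)-4-hydroxy-1-{(2R,3S,4S)-2-[(1E)-2-iodoprop-1-en-1-yl]-4-methyl-5-oxooxolan-3-yl}-3-methyl-2-oxooct-7-en-1-yl (2S,3R)-2,3-dimethyloxirane-2-carboxylate, via dicyclohexylboron E-enolate 24 (not isolated)
Conditions: (c-C6H11)2BCl, Me2NEt, Et2O, −78 to 0 °C; then 23, −78 to −20 °C; pH 7 buffer/MeOH work-up
Reagents that add atoms: chlorodicyclohexylborane, ClB(C1CCCCC1)C1CCCCC1 (its boron is carried only in 24)
Why: Paterson anti-aldol reaction of an α-acyloxy ethyl ketone, in which the (E)-boron enolate reacts through a chair transition state with C8–H eclipsing the enolate C=C (allylic strain), the ester carbonyl hydrogen-bonded to the formyl hydrogen and the lactone pointing outward, so that C10 (S) and C1 (S) should be set from C8 in the anti,anti sense.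

Step 15
Reactants: 25 aldol adduct
Product: 26 (1R,3S,4S)-1-{(2R,3S,4S)-2-[(1E)-2-iodoprop-1-en-1-yl]-4-methyl-5-oxooxolan-3-yl}-4-methoxy-3-methyl-2-oxooct-7-en-1-yl (2S,3R)-2,3-dimethyloxirane-2-carboxylate
Conditions: Me3OBF4, 1,8-bis(dimethylamino)naphthalene, 4 Å molecular sieves, CH2Cl2, rt
Reagents that add atoms: trimethyloxonium tetrafluoroborate, C[O+](C)C.F[B-](F)(F)F
Why: O-methylation with Meerwein's salt under non-basic conditions, which should avoid retro-aldol cleavage, C10 epimerisation and β-elimination.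

Step 16
Reactants: 26 methyl ether
Product: 28 (4S,5S,7R)-7-{[(2S,3R)-2,3-dimethyloxirane-2-carbonyl]oxy}-7-{(2R,3S,4S)-2-[(1E)-2-iodoprop-1-en-1-yl]-4-methyl-5-oxooxolan-3-yl}-4-methoxy-5-methyl-6-oxoheptanoic acid, via aldehyde 27 (not isolated)
Conditions: O3 (1.05 equiv), CH2Cl2, −78 °C, PPh3; then NaClO2, NaH2PO4, 2-methyl-2-butene, tBuOH/H2O, rt
Reagents that add atoms: ozone, [O-][O+]=O; sodium chlorite, [Na+].[O-]Cl=O
Why: ozonolysis of the monosubstituted alkene (again faster than the iodoalkene) followed by Kraus–Pinnick oxidation in a weakly acidic buffer, which places the carboxyl group on C3 without touching the β-methoxy ketone or the epoxide.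

Step 17
Reactants: 28 carboxylic acid
Product: 29 1,3-dioxoisoindolin-2-yl (4S,5S,7R)-7-{[(2S,3R)-2,3-dimethyloxirane-2-carbonyl]oxy}-7-{(2R,3S,4S)-2-[(1E)-2-iodoprop-1-en-1-yl]-4-methyl-5-oxooxolan-3-yl}-4-methoxy-5-methyl-6-oxoheptanoate
Conditions: N-hydroxyphthalimide, N,N'-diisopropylcarbodiimide, DMAP (cat.), CH2Cl2, rt
Reagents that add atoms: N-hydroxyphthalimide, O=C1c2ccccc2C(=O)N1O
Why: carbodiimide coupling to the redox-active N-acyloxyphthalimide, which turns the C3 carboxyl into a single-electron-reducible radical precursor.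

Step 18
Reactants: 29 N-acyloxyphthalimide
Product: 30 (3S,3aS,4R,6S,7S,10E,11aS)-7-methoxy-3,6,10-trimethyl-2,5-dioxo-2,3,3a,4,5,6,7,8,9,11a-decahydrocyclodeca[b]furan-4-yl (2S,3R)-2,3-dimethyloxirane-2-carboxylate (CNP0145898.1)
Conditions: NiCl2·6H2O (20 mol %), 2,2'-bipyridine (20 mol %), AgNO3 (30 mol %), DMF, Mg anode/reticulated vitreous carbon cathode, undivided cell, constant current (about 3 F/mol), 29 added by syringe pump to 2 mM final concentration, rt
Reagents that add atoms: none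
Why: Proposed new method: cathodically generated zerovalent nickel–bipyridine should insert into the C4–I bond of the (E)-alkenyl iodide with retention; single-electron reduction of the N-acyloxyphthalimide (at the silver-modified cathode or by monovalent nickel) expels phthalimide anion and CO2 to give the primary C3 radical, which is captured by the alkenylnickel of the same molecule, and reductive elimination from trivalent nickel forms the C3–C4 bond. The closest known reaction type is the intermolecular nickel-electrocatalytic decarboxylative alkenylation of redox-active esters with alkenyl iodides, which couples primary alkyl radicals with trisubstituted iodoalkenes without loss of alkene geometry; the intramolecular, ring-forming version is the untested part. Ring A, the ten-membered carbocycle, is closed by radical capture at nickel to an eleven-membered alkyl(alkenyl)nickelacycle followed by C(sp3)–C(sp2) reductive elimination, so no exo or endo radical addition to the alkene is involved. No new stereocentre is formed, and the E geometry of C4=C5 should be carried over from 29 because alkenylnickel species are configurationally stable. The step needs cyclisation to win over oligomerisation and over reduction of the radical, which slow addition into a dilute electrolysis and the turn imposed by the cis-fused lactone (C5 and C8 on the same face of ring B) should secure; it also needs the potential to stay below that of the C9 ketone with its C8 acyloxy group, which the easily reduced phthalimide ester and the mediated electron transfer should provide. The carboxyl carbon that activated C3 leaves as CO2 in the same step.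

**Compound list**
1 | (E)-2-methylbut-2-en-1-ol | C/C=C(\C)CO | starting material
2 | [(2R,3R)-2,3-dimethyloxiran-2-yl]methanol | OC[C@@]1(C)O[C@@H]1C | intermediate
3 | (2S,3R)-2,3-dimethyloxirane-2-carboxylic acid | OC(=O)[C@@]1(C)O[C@@H]1C | intermediate
4 | (4R)-4-benzyl-1,3-oxazolidin-2-one | O=C1N[C@H](Cc2ccccc2)CO1 | starting material
5 | 4-tert-butoxy-4-oxobutanoic acid | CC(C)(C)OC(=O)CCC(=O)O | starting material
6 | tert-butyl 4-[(4R)-4-benzyl-2-oxo-1,3-oxazolidin-3-yl]-4-oxobutanoate | CC(C)(C)OC(=O)CCC(=O)N1[C@H](Cc2ccccc2)COC1=O | intermediate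
7 | 2-methylidenebutanal (2-ethylacrolein) | CCC(=C)C=O | starting material
8 | tert-butyl (3Z)-4-[(4R)-4-benzyl-2-oxo-1,3-oxazolidin-3-yl]-4-[(dibutylboranyl)oxy]but-3-enoate | CC(C)(C)OC(=O)C/C=C(\OB(CCCC)CCCC)N1[C@H](Cc2ccccc2)COC1=O | intermediate
9 | tert-butyl (3R,4R)-3-{[(4R)-4-benzyl-2-oxo-1,3-oxazolidin-3-yl]carbonyl}-4-hydroxy-5-methylideneheptanoate | CC(C)(C)OC(=O)C[C@@H](C(=O)N1[C@H](Cc2ccccc2)COC1=O)[C@@H](O)C(=C)CC | intermediate
10 | tert-butyl (3R,4R)-4-hydroxy-3-[methoxy(methyl)carbamoyl]-5-methylideneheptanoate | CC(C)(C)OC(=O)C[C@@H](C(=O)N(C)OC)[C@@H](O)C(=C)CC | intermediate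
11 | tert-butyl (3R,4R)-4-[(tert-butyldimethylsilyl)oxy]-3-[methoxy(methyl)carbamoyl]-5-methylideneheptanoate | CC(C)(C)OC(=O)C[C@@H](C(=O)N(C)OC)[C@@H](O[Si](C)(C)C(C)(C)C)C(=C)CC | intermediate
12 | prop-1-yn-1-ylmagnesium bromide | CC#C[Mg]Br | starting material
13 | tert-butyl (3R,4R)-3-(but-2-ynoyl)-4-[(tert-butyldimethylsilyl)oxy]-5-methylideneheptanoate | CC(C)(C)OC(=O)C[C@@H](C(=O)C#CC)[C@@H](O[Si](C)(C)C(C)(C)C)C(=C)CC | intermediate
14 | tert-butyl (3S,4R)-4-[(tert-butyldimethylsilyl)oxy]-3-[(1R)-1-hydroxybut-2-yn-1-yl]-5-methylideneheptanoate | CC(C)(C)OC(=O)C[C@@H]([C@@H](O)C#CC)[C@@H](O[Si](C)(C)C(C)(C)C)C(=C)CC | intermediate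
15 | (4S,5R)-4-{(1R)-1-[(tert-butyldimethylsilyl)oxy]-2-methylidenebutyl}-5-(prop-1-yn-1-yl)oxolan-2-one | CC#C[C@@H]1OC(=O)C[C@@H]1[C@@H](O[Si](C)(C)C(C)(C)C)C(=C)CC | intermediate
16 | lithium (4S,5R)-4-{(1R)-1-[(tert-butyldimethylsilyl)oxy]-2-methylidenebutyl}-5-(prop-1-yn-1-yl)-4,5-dihydrofuran-2-olate (lithium enolate of 15) | CC#C[C@@H]1OC(O[Li])=C[C@@H]1[C@@H](O[Si](C)(C)C(C)(C)C)C(=C)CC | intermediate
17 | (3S,4S,5R)-4-{(1R)-1-[(tert-butyldimethylsilyl)oxy]-2-methylidenebutyl}-3-methyl-5-(prop-1-yn-1-yl)oxolan-2-one | CC#C[C@@H]1OC(=O)[C@@H](C)[C@@H]1[C@@H](O[Si](C)(C)C(C)(C)C)C(=C)CC | intermediate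
18 | chlorobis(cyclopentadienyl){(1E)-1-[(2R,3S,4S)-3-{(1R)-1-[(tert-butyldimethylsilyl)oxy]-2-methylidenebutyl}-4-methyl-5-oxooxolan-2-yl]prop-1-en-2-yl}zirconium | C/C(=C\[C@@H]1OC(=O)[C@@H](C)[C@@H]1[C@@H](O[Si](C)(C)C(C)(C)C)C(=C)CC)[Zr](Cl)(C1C=CC=C1)C1C=CC=C1 | intermediate
19 | (3S,4S,5R)-4-{(1R)-1-[(tert-butyldimethylsilyl)oxy]-2-methylidenebutyl}-5-[(1E)-2-iodoprop-1-en-1-yl]-3-methyloxolan-2-one | C/C(I)=C\[C@@H]1OC(=O)[C@@H](C)[C@@H]1[C@@H](O[Si](C)(C)C(C)(C)C)C(=C)CC | intermediate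
20 | (3S,4R,5R)-4-[(1R)-1-hydroxy-2-methylidenebutyl]-5-[(1E)-2-iodoprop-1-en-1-yl]-3-methyloxolan-2-one | C/C(I)=C\[C@@H]1OC(=O)[C@@H](C)[C@@H]1[C@@H](O)C(=C)CC | intermediate
21 | (1R)-1-{(2R,3S,4S)-2-[(1E)-2-iodoprop-1-en-1-yl]-4-methyl-5-oxooxolan-3-yl}-2-methylidenebutyl (2S,3R)-2,3-dimethyloxirane-2-carboxylate | C/C(I)=C\[C@@H]1OC(=O)[C@@H](C)[C@@H]1[C@@H](OC(=O)[C@@]2(C)O[C@@H]2C)C(=C)CC | intermediate
22 | (1R)-1-{(2R,3S,4S)-2-[(1E)-2-iodoprop-1-en-1-yl]-4-methyl-5-oxooxolan-3-yl}-2-oxobutyl (2S,3R)-2,3-dimethyloxirane-2-carboxylate | C/C(I)=C\[C@@H]1OC(=O)[C@@H](C)[C@@H]1[C@@H](OC(=O)[C@@]2(C)O[C@@H]2C)C(=O)CC | intermediate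
23 | pent-4-enal | C=CCCC=O | starting material
24 | (1R,2E)-2-[(dicyclohexylboranyl)oxy]-1-{(2R,3S,4S)-2-[(1E)-2-iodoprop-1-en-1-yl]-4-methyl-5-oxooxolan-3-yl}but-2-en-1-yl (2S,3R)-2,3-dimethyloxirane-2-carboxylate | C/C(I)=C\[C@@H]1OC(=O)[C@@H](C)[C@@H]1[C@@H](OC(=O)[C@@]2(C)O[C@@H]2C)/C(OB(C2CCCCC2)C2CCCCC2)=C\C | intermediate
25 | (1R,3S,4S)-4-hydroxy-1-{(2R,3S,4S)-2-[(1E)-2-iodoprop-1-en-1-yl]-4-methyl-5-oxooxolan-3-yl}-3-methyl-2-oxooct-7-en-1-yl (2S,3R)-2,3-dimethyloxirane-2-carboxylate | C/C(I)=C\[C@@H]1OC(=O)[C@@H](C)[C@@H]1[C@@H](OC(=O)[C@@]2(C)O[C@@H]2C)C(=O)[C@@H](C)[C@@H](O)CCC=C | intermediate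
26 | (1R,3S,4S)-1-{(2R,3S,4S)-2-[(1E)-2-iodoprop-1-en-1-yl]-4-methyl-5-oxooxolan-3-yl}-4-methoxy-3-methyl-2-oxooct-7-en-1-yl (2S,3R)-2,3-dimethyloxirane-2-carboxylate | C/C(I)=C\[C@@H]1OC(=O)[C@@H](C)[C@@H]1[C@@H](OC(=O)[C@@]2(C)O[C@@H]2C)C(=O)[C@@H](C)[C@@H](OC)CCC=C | intermediate
27 | (1R,3S,4S)-1-{(2R,3S,4S)-2-[(1E)-2-iodoprop-1-en-1-yl]-4-methyl-5-oxooxolan-3-yl}-4-methoxy-3-methyl-2,7-dioxoheptyl (2S,3R)-2,3-dimethyloxirane-2-carboxylate | C/C(I)=C\[C@@H]1OC(=O)[C@@H](C)[C@@H]1[C@@H](OC(=O)[C@@]2(C)O[C@@H]2C)C(=O)[C@@H](C)[C@@H](OC)CCC=O | intermediate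
28 | (4S,5S,7R)-7-{[(2S,3R)-2,3-dimethyloxirane-2-carbonyl]oxy}-7-{(2R,3S,4S)-2-[(1E)-2-iodoprop-1-en-1-yl]-4-methyl-5-oxooxolan-3-yl}-4-methoxy-5-methyl-6-oxoheptanoic acid | C/C(I)=C\[C@@H]1OC(=O)[C@@H](C)[C@@H]1[C@@H](OC(=O)[C@@]2(C)O[C@@H]2C)C(=O)[C@@H](C)[C@@H](OC)CCC(=O)O | intermediate
29 | 1,3-dioxoisoindolin-2-yl (4S,5S,7R)-7-{[(2S,3R)-2,3-dimethyloxirane-2-carbonyl]oxy}-7-{(2R,3S,4S)-2-[(1E)-2-iodoprop-1-en-1-yl]-4-methyl-5-oxooxolan-3-yl}-4-methoxy-5-methyl-6-oxoheptanoate | C/C(I)=C\[C@@H]1OC(=O)[C@@H](C)[C@@H]1[C@@H](OC(=O)[C@@]2(C)O[C@@H]2C)C(=O)[C@@H](C)[C@@H](OC)CCC(=O)ON1C(=O)c2ccccc2C1=O | intermediate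
30 | (3S,3aS,4R,6S,7S,10E,11aS)-7-methoxy-3,6,10-trimethyl-2,5-dioxo-2,3,3a,4,5,6,7,8,9,11a-decahydrocyclodeca[b]furan-4-yl (2S,3R)-2,3-dimethyloxirane-2-carboxylate (CNP0145898.1) | CO[C@H]1CC/C(C)=C/[C@@H]2OC(=O)[C@@H](C)[C@@H]2[C@@H](OC(=O)[C@@]2(C)O[C@@H]2C)C(=O)[C@H]1C | target

**Step count and risks**
Total step count: 18. Longest linear sequence: 16 steps (steps 3–18, from 4 and 5); steps 1–2 make the side-chain acid 3.

Steps most likely to fail:

1. Step 18. The C3 radical may be reduced or captured by nickel on another molecule, giving the decarboxylated open chain or oligomers instead of ring A; the strain of the E-cyclodecene slows closure further. Fallback with known chemistry (B-alkyl Suzuki–Miyaura macrocyclisation), setting out from 22 and returning at 30: the same (c-C6H11)2BCl/Me2NEt anti-aldol with acrolein in place of 23 should give the C1 allylic alcohol F1. Me3OBF4 with 1,8-bis(dimethylamino)naphthalene gives the methyl ether F2. Hydroboration of the monosubstituted alkene with 9-borabicyclo[3.3.1]nonane (THF, 0 °C; faster than attack on the hindered ketone) gives the C3 alkylborane F3. Slow addition of F3 to Pd(dppf)Cl2, AsPh3 and Cs2CO3 in DMF/THF/H2O couples C3 with C4 and gives 30.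

2. Step 14. The chloroborane may open the epoxide of the ester during enolisation, and facial selectivity may erode with the larger C7 substituent. Fallback, setting out from 19 and returning at 26, with the aldol run before the ester is installed: ozonolysis of 19 (O3, CH2Cl2, −78 °C; Me2S) gives the α-silyloxy ethyl ketone F4. Its (E)-dicyclohexylboron enolate and 23 should give the anti-aldol adduct F5; allylic strain and dipole opposition by the C8 silyloxy group are expected to favour the same isomer, with a lower bias. Me3OBF4 methylation gives the methyl ether F6. HF·pyridine frees the C8 hydroxyl as the α-hydroxy ketone F7. Shiina esterification of F7 with 3 gives 26.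

3. Step 10. The zirconium hydride may attack the lactone carbonyl, or zirconium may be placed at C5, from where β-elimination of the lactone oxygen would give an allene. Fallback, setting out from 17 and returning at 19: platinum-catalysed syn-hydrosilylation (PtCl2, XPhos, Et3SiH, THF, 50 °C), which places silicon on C4, distal to the oxygen-bearing C6, should give the (E)-alkenylsilane F8. Iododesilylation of F8 with N-iodosuccinimide in hexafluoroisopropanol, with retention, gives 19.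

**Further compounds**
F1 | step 18 | (1R,3S,4S)-4-hydroxy-1-{(2R,3S,4S)-2-[(1E)-2-iodoprop-1-en-1-yl]-4-methyl-5-oxooxolan-3-yl}-3-methyl-2-oxohex-5-en-1-yl (2S,3R)-2,3-dimethyloxirane-2-carboxylate | C/C(I)=C\[C@@H]1OC(=O)[C@@H](C)[C@@H]1[C@@H](OC(=O)[C@@]2(C)O[C@@H]2C)C(=O)[C@@H](C)[C@@H](O)C=C
F2 | step 18 | (1R,3S,4S)-1-{(2R,3S,4S)-2-[(1E)-2-iodoprop-1-en-1-yl]-4-methyl-5-oxooxolan-3-yl}-4-methoxy-3-methyl-2-oxohex-5-en-1-yl (2S,3R)-2,3-dimethyloxirane-2-carboxylate | C/C(I)=C\[C@@H]1OC(=O)[C@@H](C)[C@@H]1[C@@H](OC(=O)[C@@]2(C)O[C@@H]2C)C(=O)[C@@H](C)[C@@H](OC)C=C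
F3 | step 18 | (1R,3S,4S)-6-(9-borabicyclo[3.3.1]nonan-9-yl)-1-{(2R,3S,4S)-2-[(1E)-2-iodoprop-1-en-1-yl]-4-methyl-5-oxooxolan-3-yl}-4-methoxy-3-methyl-2-oxohexyl (2S,3R)-2,3-dimethyloxirane-2-carboxylate | C/C(I)=C\[C@@H]1OC(=O)[C@@H](C)[C@@H]1[C@@H](OC(=O)[C@@]2(C)O[C@@H]2C)C(=O)[C@@H](C)[C@@H](OC)CCB1C2CCCC1CCC2
F4 | step 14 | (3S,4S,5R)-4-{(1R)-1-[(tert-butyldimethylsilyl)oxy]-2-oxobutyl}-5-[(1E)-2-iodoprop-1-en-1-yl]-3-methyloxolan-2-one | C/C(I)=C\[C@@H]1OC(=O)[C@@H](C)[C@@H]1[C@@H](O[Si](C)(C)C(C)(C)C)C(=O)CC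
F5 | step 14 | (3S,4S,5R)-4-{(1R,3S,4S)-1-[(tert-butyldimethylsilyl)oxy]-4-hydroxy-3-methyl-2-oxooct-7-en-1-yl}-5-[(1E)-2-iodoprop-1-en-1-yl]-3-methyloxolan-2-one | C/C(I)=C\[C@@H]1OC(=O)[C@@H](C)[C@@H]1[C@@H](O[Si](C)(C)C(C)(C)C)C(=O)[C@@H](C)[C@@H](O)CCC=C
F6 | step 14 | (3S,4S,5R)-4-{(1R,3S,4S)-1-[(tert-butyldimethylsilyl)oxy]-4-methoxy-3-methyl-2-oxooct-7-en-1-yl}-5-[(1E)-2-iodoprop-1-en-1-yl]-3-methyloxolan-2-one | C/C(I)=C\[C@@H]1OC(=O)[C@@H](C)[C@@H]1[C@@H](O[Si](C)(C)C(C)(C)C)C(=O)[C@@H](C)[C@@H](OC)CCC=C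
F7 | step 14 | (3S,4R,5R)-4-[(1R,3S,4S)-1-hydroxy-4-methoxy-3-methyl-2-oxooct-7-en-1-yl]-5-[(1E)-2-iodoprop-1-en-1-yl]-3-methyloxolan-2-one | C/C(I)=C\[C@@H]1OC(=O)[C@@H](C)[C@@H]1[C@@H](O)C(=O)[C@@H](C)[C@@H](OC)CCC=C
F8 | step 10 | (3S,4S,5R)-4-{(1R)-1-[(tert-butyldimethylsilyl)oxy]-2-methylidenebutyl}-3-methyl-5-[(1E)-2-(triethylsilyl)prop-1-en-1-yl]oxolan-2-one | C/C(=C\[C@@H]1OC(=O)[C@@H](C)[C@@H]1[C@@H](O[Si](C)(C)C(C)(C)C)C(=C)CC)[Si](CC)(CC)CC
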